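Removing the C6 hydroxymethyl carbon of ring A leaves the mono-orsellinate of 2-prenyl-5-(hydroxymethyl)resorcinol. In that ring the two phenol oxygens (O1, O3) are mirror-related through the C2–C5 axis, so prenylation and mono-acylation need no regiocontrol. The key step adds the last carbon: phenylboronic acid tethers formaldehyde to the free O1–H phenol and delivers it to C6, the only unsubstituted ortho carbon (C2 carries the prenyl group). This forms the C6–CH2 bond and closes a temporary 1,3,2-dioxaborin across O1 and the new CH2O in one operation. Its precursor is ester 13, with the C5 CH2OH and both ring B phenols silylated.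

Key step: step 7

Remarks on the chemistry:
- The target is achiral and its alkene carries two identical methyl groups, so no stereochemical control is needed.
- Ring A is numbered C1 (OH), C2 (prenyl), C3 (ester O), C4 (H), C5 and C6 (CH2OH); ring B is the orsellinate ring.
- In 13 the para carbon C4 is unsubstituted as well, so C6 is singled out by the ortho reach of the boron tether together with the blocked C2, not by blocking alone.
- The phenolic acetals are removed under non-protic conditions, because protic acid would cleave the benzylic silyl ether and can close a chroman onto the prenyl group.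
- Orsellinic acid is assumed to be used dried (it is sold as a hydrate).

Step 1
Reactants: 1 3,5-dihydroxybenzyl alcohol
Product: 2 [3,5-bis(methoxymethoxy)phenyl]methanol
Conditions: NaH (2.1 equiv), DMF, 0 °C; MOMCl (2.1 equiv), 0 °C to rt
Reagents that add atoms: chloromethyl methyl ether (MOMCl), COCCl
Why: Williamson-type O-alkylation: two equivalents of NaH deprotonate only the two phenols, and the resulting bis-phenoxide should consume both equivalents of the chloromethyl ether before the far less acidic, neutral benzylic alcohol can react.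

Step 2
Reactants: 2 [3,5-bis(methoxymethoxy)phenyl]methanol
Product: 3 tert-butyl{[3,5-bis(methoxymethoxy)phenyl]methoxy}dimethylsilane
Conditions: TBSCl, imidazole, DMF, rt
Reagents that add atoms: tert-butyldimethylsilyl chloride (TBSCl), CC(C)(C)[Si](C)(C)Cl
Why: Imidazole-promoted silylation of a primary alcohol (nucleophilic substitution at silicon), to which the two acetals are inert.

Step 3
Reactants: 3 tert-butyl{[3,5-bis(methoxymethoxy)phenyl]methoxy}dimethylsilane; 4 prenyl bromide (1-bromo-3-methylbut-2-ene)
Product: 6 tert-butyl{[3,5-bis(methoxymethoxy)-4-(3-methylbut-2-en-1-yl)phenyl]methoxy}dimethylsilane, via aryllithium 5 (not isolated)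
Conditions: n-BuLi, THF, 0 °C; CuBr·SMe2 (0.2 equiv), −40 °C; 4, −40 °C to rt
Reagents that add atoms: prenyl bromide (4), CC(C)=CCBr
Why: Directed ortho-metalation followed by copper-catalysed allylic substitution: the C–H between the two OCH2OCH3 groups is the most acidic ring position and is chelated from both sides, and the aryl nucleophile should attack the unhindered CH2 terminus of the primary allylic bromide (SN2 rather than SN2′) to give the linear prenyl group.

Step 4
Reactants: 6 tert-butyl{[3,5-bis(methoxymethoxy)-4-(3-methylbut-2-en-1-yl)phenyl]methoxy}dimethylsilane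
Product: 8 5-({[tert-butyl(dimethyl)silyl]oxy}methyl)-2-(3-methylbut-2-en-1-yl)benzene-1,3-diol, via bis(trimethylsilyl) ether 7 (not isolated)
Conditions: TMSOTf (5 equiv), 2,2′-bipyridyl (7.5 equiv), MeCN, 0 °C to rt; then H2O, rt
Reagents that add atoms: none
Why: Non-protic cleavage of aryl methoxymethyl ethers: the silyl triflate/bipyridyl pair exchanges each aryl acetal for an aryl trimethylsilyl ether while the methoxymethyl cation is trapped as a pyridinium salt, and water then hydrolyses the labile aryl O–SiMe3 bonds, so no Brønsted acid strong enough to remove the primary silyl ether or to cyclise the ortho-prenylphenol to a chroman should ever be present.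

Step 5
Reactants: 9 orsellinic acid (2,4-dihydroxy-6-methylbenzoic acid)
Product: 11 2,4-bis{[tert-butyl(dimethyl)silyl]oxy}-6-methylbenzoic acid, via silyl ester 10 (not isolated)
Conditions: TBSCl (3.5 equiv), imidazole (7 equiv), DMF, rt; then AcOH/THF/H2O, rt; used without storage
Reagents that add atoms: tert-butyldimethylsilyl chloride (TBSCl), CC(C)(C)[Si](C)(C)Cl
Why: Exhaustive silylation followed by selective hydrolysis of the silyl ester, which is far more labile towards aqueous acetic acid than the two aryl silyl ethers.

Step 6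
Reactants: 11 2,4-bis{[tert-butyl(dimethyl)silyl]oxy}-6-methylbenzoic acid; 8 5-({[tert-butyl(dimethyl)silyl]oxy}methyl)-2-(3-methylbut-2-en-1-yl)benzene-1,3-diol
Product: 13 5-({[tert-butyl(dimethyl)silyl]oxy}methyl)-3-hydroxy-2-(3-methylbut-2-en-1-yl)phenyl 2,4-bis{[tert-butyl(dimethyl)silyl]oxy}-6-methylbenzoate, via acid chloride 12 (not isolated)
Conditions: 11, 1-chloro-N,N,2-trimethylprop-1-en-1-amine (1.1 equiv), CH2Cl2, 0 °C to rt; then added slowly to 8 (2.5 equiv, excess recovered), Et3N, DMAP (0.2 equiv), CH2Cl2, 0 °C to rt
Reagents that add atoms: none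
Why: Neutral acid chloride formation with the α-chloroenamine followed by DMAP-catalysed acylation of a phenol (nucleophilic acyl substitution): because O1 and O3 of 8 are exchanged by the mirror plane through C2 and C5, either phenol gives the same ester, and slow addition to an excess of the diol should hold back the bis-ester.

Step 7
Reactants: 13 5-({[tert-butyl(dimethyl)silyl]oxy}methyl)-3-hydroxy-2-(3-methylbut-2-en-1-yl)phenyl 2,4-bis{[tert-butyl(dimethyl)silyl]oxy}-6-methylbenzoate; 14 phenylboronic acid; 15 formaldehyde (as paraformaldehyde)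
Product: 17 5-({[tert-butyl(dimethyl)silyl]oxy}methyl)-8-(3-methylbut-2-en-1-yl)-2-phenyl-4H-1,3,2-benzodioxaborin-7-yl 2,4-bis{[tert-butyl(dimethyl)silyl]oxy}-6-methylbenzoate, via boronate half ester 16 (not isolated)
Conditions: PhB(OH)2 (1.5 equiv), (CH2O)n (excess, in portions), EtCO2H (0.3 equiv), PhMe, 90 °C, 4 Å MS
Reagents that add atoms: phenylboronic acid (14), OB(O)c1ccccc1; formaldehyde from paraformaldehyde (15), C=O
Why: Phenylboronic acid esterifies the free C1 phenol of 13 to the half ester 16, whose Lewis acidic boron binds formaldehyde through oxygen, and the activated CH2 carbon is then attacked by C6 in a six-membered cyclic transition state (O1–B–O–CH2···C6–C1); loss of the C6 proton restores ring A and loss of water from boron leaves the neutral cyclic boronate 17. The closest known reaction type is the boronic acid-templated, ortho-specific hydroxymethylation of phenols with formaldehyde, which is established for alkyl-substituted phenols and gives isolable 2-phenyl-4H-1,3,2-benzodioxaborins. The 1,3,2-dioxaborin ring is closed by the C6–CH2 bond itself, a 6-endo-trig Friedel–Crafts-type hydroxyalkylation inside the boron chelate, the O1–B and B–OCH2 bonds having formed beforehand by reversible condensation. No stereocentre is created. The step needs site selectivity (C6 over the equally unsubstituted C4, over ring B and over the prenyl alkene), and the substrate secures it: the tether from O1 reaches only ortho carbons, C2 is blocked by the prenyl group, C4 is para to O1 and out of reach, ring B has no free phenol to bind boron, and a Prins-type attack on the alkene would need an eight-membered array. The weakly acidic, water-free medium should leave the aryl ester, the silyl ethers and the ortho-prenylphenol intact.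

Step 8
Reactants: 17 5-({[tert-butyl(dimethyl)silyl]oxy}methyl)-8-(3-methylbut-2-en-1-yl)-2-phenyl-4H-1,3,2-benzodioxaborin-7-yl 2,4-bis{[tert-butyl(dimethyl)silyl]oxy}-6-methylbenzoate
Product: 18 5-({[tert-butyl(dimethyl)silyl]oxy}methyl)-3-hydroxy-4-(hydroxymethyl)-2-(3-methylbut-2-en-1-yl)phenyl 2,4-bis{[tert-butyl(dimethyl)silyl]oxy}-6-methylbenzoate
Conditions: 2,2-dimethylpropane-1,3-diol (5 equiv), THF, rt
Reagents that add atoms: none
Why: Boronate transesterification: the aliphatic 1,3-diol forms the more stable dialkyl boronate and so should release the C1 phenol and the C6 benzylic alcohol under neutral conditions that leave the aryl ester, the silyl ethers and the prenyl group untouched.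

Step 9
Reactants: 18 5-({[tert-butyl(dimethyl)silyl]oxy}methyl)-3-hydroxy-4-(hydroxymethyl)-2-(3-methylbut-2-en-1-yl)phenyl 2,4-bis{[tert-butyl(dimethyl)silyl]oxy}-6-methylbenzoate
Product: 19 3-hydroxy-4,5-bis(hydroxymethyl)-2-(3-methylbut-2-en-1-yl)phenyl 2,4-dihydroxy-6-methylbenzoate (CNP0159803.0)
Conditions: TBAF (4 equiv), AcOH (4 equiv), THF, 0 °C to rt
Reagents that add atoms: none
Why: Fluoride-induced desilylation of the two aryl and the one primary silyl ether: buffering with acetic acid keeps the liberated phenoxides protonated so that the aryl ester should be neither cleaved nor transferred, and the absence of strong acid protects the prenylphenol and the o-hydroxybenzyl alcohol.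

Compound list
1 | 3,5-dihydroxybenzyl alcohol | OCc1cc(O)cc(O)c1 | starting material
2 | [3,5-bis(methoxymethoxy)phenyl]methanol | COCOc1cc(CO)cc(OCOC)c1 | intermediate
3 | tert-butyl{[3,5-bis(methoxymethoxy)phenyl]methoxy}dimethylsilane | COCOc1cc(CO[Si](C)(C)C(C)(C)C)cc(OCOC)c1 | intermediate
4 | prenyl bromide (1-bromo-3-methylbut-2-ene) | CC(C)=CCBr | starting material
5 | [4-({[tert-butyl(dimethyl)silyl]oxy}methyl)-2,6-bis(methoxymethoxy)phenyl]lithium | [Li]c1c(OCOC)cc(CO[Si](C)(C)C(C)(C)C)cc1OCOC | intermediate
6 | tert-butyl{[3,5-bis(methoxymethoxy)-4-(3-methylbut-2-en-1-yl)phenyl]methoxy}dimethylsilane | COCOc1cc(CO[Si](C)(C)C(C)(C)C)cc(OCOC)c1CC=C(C)C | intermediate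
7 | tert-butyldimethyl{[4-(3-methylbut-2-en-1-yl)-3,5-bis(trimethylsilyloxy)phenyl]methoxy}silane | CC(C)=CCc1c(O[Si](C)(C)C)cc(CO[Si](C)(C)C(C)(C)C)cc1O[Si](C)(C)C | intermediate
8 | 5-({[tert-butyl(dimethyl)silyl]oxy}methyl)-2-(3-methylbut-2-en-1-yl)benzene-1,3-diol | CC(C)=CCc1c(O)cc(CO[Si](C)(C)C(C)(C)C)cc1O | intermediate
9 | orsellinic acid (2,4-dihydroxy-6-methylbenzoic acid) | Cc1cc(O)cc(O)c1C(=O)O | starting material
10 | tert-butyldimethylsilyl 2,4-bis{[tert-butyl(dimethyl)silyl]oxy}-6-methylbenzoate | Cc1cc(O[Si](C)(C)C(C)(C)C)cc(O[Si](C)(C)C(C)(C)C)c1C(=O)O[Si](C)(C)C(C)(C)C | intermediate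
11 | 2,4-bis{[tert-butyl(dimethyl)silyl]oxy}-6-methylbenzoic acid | Cc1cc(O[Si](C)(C)C(C)(C)C)cc(O[Si](C)(C)C(C)(C)C)c1C(=O)O | intermediate
12 | 2,4-bis{[tert-butyl(dimethyl)silyl]oxy}-6-methylbenzoyl chloride | Cc1cc(O[Si](C)(C)C(C)(C)C)cc(O[Si](C)(C)C(C)(C)C)c1C(Cl)=O | intermediate
13 | 5-({[tert-butyl(dimethyl)silyl]oxy}methyl)-3-hydroxy-2-(3-methylbut-2-en-1-yl)phenyl 2,4-bis{[tert-butyl(dimethyl)silyl]oxy}-6-methylbenzoate | CC(C)=CCc1c(O)cc(CO[Si](C)(C)C(C)(C)C)cc1OC(=O)c1c(C)cc(O[Si](C)(C)C(C)(C)C)cc1O[Si](C)(C)C(C)(C)C | intermediate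
14 | phenylboronic acid | OB(O)c1ccccc1 | starting material
15 | formaldehyde (used as paraformaldehyde) | C=O | starting material
16 | 5-({[tert-butyl(dimethyl)silyl]oxy}methyl)-3-{[hydroxy(phenyl)boranyl]oxy}-2-(3-methylbut-2-en-1-yl)phenyl 2,4-bis{[tert-butyl(dimethyl)silyl]oxy}-6-methylbenzoate | CC(C)=CCc1c(OB(O)c2ccccc2)cc(CO[Si](C)(C)C(C)(C)C)cc1OC(=O)c1c(C)cc(O[Si](C)(C)C(C)(C)C)cc1O[Si](C)(C)C(C)(C)C | intermediate
17 | 5-({[tert-butyl(dimethyl)silyl]oxy}methyl)-8-(3-methylbut-2-en-1-yl)-2-phenyl-4H-1,3,2-benzodioxaborin-7-yl 2,4-bis{[tert-butyl(dimethyl)silyl]oxy}-6-methylbenzoate | CC(C)=CCc1c(OC(=O)c2c(C)cc(O[Si](C)(C)C(C)(C)C)cc2O[Si](C)(C)C(C)(C)C)cc(CO[Si](C)(C)C(C)(C)C)c2COB(c3ccccc3)Oc12 | intermediate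
18 | 5-({[tert-butyl(dimethyl)silyl]oxy}methyl)-3-hydroxy-4-(hydroxymethyl)-2-(3-methylbut-2-en-1-yl)phenyl 2,4-bis{[tert-butyl(dimethyl)silyl]oxy}-6-methylbenzoate | CC(C)=CCc1c(OC(=O)c2c(C)cc(O[Si](C)(C)C(C)(C)C)cc2O[Si](C)(C)C(C)(C)C)cc(CO[Si](C)(C)C(C)(C)C)c(CO)c1O | intermediate
19 | 3-hydroxy-4,5-bis(hydroxymethyl)-2-(3-methylbut-2-en-1-yl)phenyl 2,4-dihydroxy-6-methylbenzoate (achiral; no stereodescriptor) | CC(C)=CCc1c(OC(=O)c2c(C)cc(O)cc2O)cc(CO)c(CO)c1O | target

Total step count: 9.
Longest linear sequence: 8 steps (steps 1, 2, 3, 4, 6, 7, 8 and 9 from compound 1; step 5 prepares the acyl partner in parallel).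

Steps most likely to fail

Step 7. The C–C bond formation may stall because C6 is flanked by the silyloxymethyl group, and prolonged heating could then lead to loss of silyl groups or to cyclisation of the phenol onto the prenyl alkene. The fallback sets out from 13 and changes both the template and the oxidation level of the incoming carbon. Magnesium phenoxide-directed ortho-formylation (MgCl2, Et3N, paraformaldehyde, MeCN, reflux) is ortho-specific through a magnesium chelate, and with C2 blocked it should give the salicylaldehyde F1. Reduction of the aldehyde (NaBH4, THF/EtOH, −20 °C), which is much faster than attack on the hindered aryl ester, comes back to the route at 18, so that 17 and step 8 are bypassed.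

Step 6. Over-acylation to the bis-ester, slow coupling of the di-ortho-substituted acid chloride with the hindered phenol, and silyl transfer between phenols during a long reaction are the likely failure modes. The fallback sets out from 8 and reverses the order of the two events. The boron-templated hydroxymethylation is run first with one equivalent of PhB(OH)2 (paraformaldehyde, EtCO2H cat., PhMe, 90 °C). By the same symmetry argument this should give the mono-dioxaborin F2, with unreacted 8 recycled. In F2 O1 and the new CH2O are masked and only the O3–H phenol remains, so it can be acylated with an excess of acid chloride 12 (Et3N, DMAP, CH2Cl2) without any possibility of a second acylation. The route is rejoined at 17.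

Step 4. Exchange of the second acetal may remain incomplete, or the benzylic silyl ether may be lost under the silyl triflate. The fallback sets out from 6 and accepts the loss of the silyl group. Protic cleavage of all three protecting groups (HCl, MeOH, rt) should give the triol F3. Exhaustive silylation (TBSCl, imidazole, DMF) then gives the tris-silyl ether F4. Selective removal of the two aryl silyl ethers in the presence of the alkyl silyl ether (KHF2, MeOH, rt) comes back to the route at 8.

Further compounds
F1 | step 7 | 5-({[tert-butyl(dimethyl)silyl]oxy}methyl)-4-formyl-3-hydroxy-2-(3-methylbut-2-en-1-yl)phenyl 2,4-bis{[tert-butyl(dimethyl)silyl]oxy}-6-methylbenzoate | CC(C)=CCc1c(OC(=O)c2c(C)cc(O[Si](C)(C)C(C)(C)C)cc2O[Si](C)(C)C(C)(C)C)cc(CO[Si](C)(C)C(C)(C)C)c(C=O)c1O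
F2 | step 6 | 5-({[tert-butyl(dimethyl)silyl]oxy}methyl)-8-(3-methylbut-2-en-1-yl)-2-phenyl-4H-1,3,2-benzodioxaborin-7-ol | CC(C)=CCc1c(O)cc(CO[Si](C)(C)C(C)(C)C)c2COB(c3ccccc3)Oc12
F3 | step 4 | 5-(hydroxymethyl)-2-(3-methylbut-2-en-1-yl)benzene-1,3-diol | CC(C)=CCc1c(O)cc(CO)cc1O
F4 | step 4 | tert-butyl{[3,5-bis({[tert-butyl(dimethyl)silyl]oxy})-4-(3-methylbut-2-en-1-yl)phenyl]methoxy}dimethylsilane | CC(C)=CCc1c(O[Si](C)(C)C(C)(C)C)cc(CO[Si](C)(C)C(C)(C)C)cc1O[Si](C)(C)C(C)(C)C
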